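**Retrosynthetic overview**

- Feature: in ring A, C6 is the only unsubstituted carbon ortho to the C1 carboxyl, and the C1 carboxyl plus the C6 2-oxononyl chain is the hydrolysed form of the lactone ring of a 3-heptylisocoumarin.
- Disconnection 1: the depside aryl ester C(=O)–O, giving a ring A acid (ketone masked as a dioxolane) and the C4 hydroxyl of benzyl orsellinate (ring B).
- Disconnection 2: the isocoumarin C4a–C4 bond (ring A C6–CH2) and the lactone C3–O bond, by carboxylate-directed C–H annulation of 2,4-dimethoxybenzoic acid with the octanoyl sulfoxonium ylide.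
- Ring order: rings A and B are purchased; the only ring made is the lactone ring (step 2). It carries the acid half through the selective demethylation and is reopened in step 4.

Key step: step 2

Remark on the chemistry: a free 2-(2-oxoalkyl)benzoic acid closes back to the isocoumarin under acid or on carboxyl activation, so the ketone is ketalised on the benzyl ester, not on the free acid. The target has no stereocentre.

**Route**

Step 1
Reactants: 1 trimethylsulfoxonium iodide; 2 octanoyl chloride
Product: 4 1-[dimethyl(oxo)-lambda6-sulfanylidene]nonan-2-one, via dimethylsulfoxonium methylide 3 (not isolated)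
Conditions: 1 (3 equiv), KOtBu (3 equiv), THF, reflux; then 2 (1 equiv), 0 °C to rt
Reagents that add atoms: none
Why: Acylation of a sulfur ylide: KOtBu turns 1 into methylide 3, whose carbon attacks the acid chloride, and a second equivalent of 3 removes the now acidic alpha proton to give the stabilised beta-keto sulfoxonium ylide 4.

Step 2
Reactants: 5 2,4-dimethoxybenzoic acid; 4 1-[dimethyl(oxo)-lambda6-sulfanylidene]nonan-2-one
Product: 8 3-heptyl-6,8-dimethoxy-1H-isochromen-1-one, via keto acid 6 (not isolated), via hemiketal lactone 7 (not isolated)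
Conditions: [Cp*RhCl2]2 (2.5 mol %), AgSbF6 (10 mol %), NaOAc (30 mol %), (CF3)2CHOH, 80 °C
Reagents that add atoms: none
Why: The carboxylate of 5 binds the cationic Cp*Rh fragment (trivalent rhodium, freed of chloride by AgSbF6), and acetate-assisted concerted metalation-deprotonation at C6 gives a five-membered rhodacycle; ylide 4 then coordinates through carbon, loses dimethyl sulfoxide to form a rhodium carbene, the aryl group migrates onto the carbene carbon to make the C6–CH bond, and protodemetalation releases keto acid 6 and returns the catalyst without an external oxidant. The closest known reaction type is the carboxylate-directed C–H acylmethylation/annulation of benzoic acids with sulfoxonium ylides to 3-substituted isocoumarins under trivalent rhodium or divalent ruthenium catalysis. The lactone ring closes by 6-exo-trig addition of the carboxyl oxygen to the ketone carbonyl (hemiketal 7), followed by dehydration to the enol lactone 8 in the hot acidic fluoroalcohol medium. No stereocentre remains, because the hemiketal carbon of 7 becomes sp2 on dehydration. The step needs site selectivity and a single insertion: the C2 methoxy group blocks one ortho position, so C6 carries the only C–H bond the carboxylate can deliver rhodium to, and there is no second ortho C–H bond for a further insertion.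

Step 3
Reactants: 8 3-heptyl-6,8-dimethoxy-1H-isochromen-1-one
Product: 9 3-heptyl-8-hydroxy-6-methoxy-1H-isochromen-1-one
Conditions: BCl3 (1.2 equiv), CH2Cl2, −78 °C to 0 °C; then H2O
Reagents that add atoms: none
Why: Chelation-controlled Lewis acid ether cleavage: BCl3 bridges the lactone carbonyl and the peri C8 methoxy oxygen in a six-membered chelate, so chloride should remove only that methyl group and leave the C6 methoxy group and the enol lactone untouched.

Step 4
Reactants: 9 3-heptyl-8-hydroxy-6-methoxy-1H-isochromen-1-one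
Product: 10 2-hydroxy-4-methoxy-6-(2-oxononyl)benzoic acid
Conditions: KOH (2 M aq.), EtOH, 60 °C; then 1 M HCl, 0 °C, to pH 3, extract cold
Reagents that add atoms: potassium hydroxide (its oxygen ends in the carboxyl group), [K+].[OH-]
Why: Saponification of the enol lactone: hydroxide adds to the lactone carbonyl, the enolate that leaves tautomerises to the ketone, and cold acidification should give the open keto acid before it can recyclise or decarboxylate.

Step 5
Reactants: 10 2-hydroxy-4-methoxy-6-(2-oxononyl)benzoic acid
Product: 11 benzyl 2-hydroxy-4-methoxy-6-(2-oxononyl)benzoate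
Conditions: BnBr (1.1 equiv), KHCO3, DMF, rt
Reagents that add atoms: benzyl bromide, BrCc1ccccc1
Why: SN2 O-alkylation of the carboxylate: KHCO3 ionises only the carboxylic acid (the C2 hydroxyl is hydrogen-bonded and stays protonated), and because the carboxyl group acts as a nucleophile and is never activated, the ketone cannot close onto it.

Step 6
Reactants: 11 benzyl 2-hydroxy-4-methoxy-6-(2-oxononyl)benzoate
Product: 12 benzyl 2-[(2-heptyl-1,3-dioxolan-2-yl)methyl]-6-hydroxy-4-methoxybenzoate
Conditions: TMSOCH2CH2OTMS (2.5 equiv), TMSOTf (0.1 equiv), CH2Cl2, −78 °C to −20 °C; then pyridine, aq. NaHCO3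
Reagents that add atoms: 1,2-bis(trimethylsilyloxy)ethane, C[Si](C)(C)OCCO[Si](C)(C)C
Why: Noyori ketalisation, driven by formation of hexamethyldisiloxane and run below 0 °C, so acid-promoted enol lactonisation of the benzyl ester should not compete; any silyl ether formed on the phenol is lost in the bicarbonate work-up.

Step 7
Reactants: 12 benzyl 2-[(2-heptyl-1,3-dioxolan-2-yl)methyl]-6-hydroxy-4-methoxybenzoate
Product: 13 2-[(2-heptyl-1,3-dioxolan-2-yl)methyl]-6-hydroxy-4-methoxybenzoic acid
Conditions: H2 (1 atm), 10 % Pd/C, EtOAc, rt; filter, concentrate cold, use at once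
Reagents that add atoms: none
Why: Hydrogenolysis of the benzyl ester over palladium on carbon under neutral conditions, to which the dioxolane, the aryl methyl ether and the phenol are inert; the acid is carried on directly so that it has little time to act on its own ketal.

Step 8
Reactants: 14 orsellinic acid (2,4-dihydroxy-6-methylbenzoic acid)
Product: 15 benzyl 2,4-dihydroxy-6-methylbenzoate (benzyl orsellinate)
Conditions: BnBr (1.05 equiv), KHCO3, DMF, rt
Reagents that add atoms: benzyl bromide, BrCc1ccccc1
Why: SN2 O-alkylation of the carboxylate: under bicarbonate only the carboxylic acid is ionised, so the ester should form without ether formation at either phenol.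

Step 9
Reactants: 13 2-[(2-heptyl-1,3-dioxolan-2-yl)methyl]-6-hydroxy-4-methoxybenzoic acid; 15 benzyl 2,4-dihydroxy-6-methylbenzoate
Product: 16 benzyl 4-({2-[(2-heptyl-1,3-dioxolan-2-yl)methyl]-6-hydroxy-4-methoxybenzoyl}oxy)-2-hydroxy-6-methylbenzoate
Conditions: DCC (1.1 equiv), DMAP (0.1 equiv), CH2Cl2, 0 °C to rt
Reagents that add atoms: none
Why: Steglich esterification: DCC gives the O-acylisourea and DMAP relays the acyl group to the phenol, the masked ketone cannot close onto the activated carboxyl, the C4 hydroxyl of 15 is the only hydroxyl in either partner not hydrogen-bonded to an ortho carbonyl group and should react selectively, and the medium stays non-acidic for the ketal.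

Step 10
Reactants: 16 benzyl 4-({2-[(2-heptyl-1,3-dioxolan-2-yl)methyl]-6-hydroxy-4-methoxybenzoyl}oxy)-2-hydroxy-6-methylbenzoate
Product: 17 benzyl 2-hydroxy-4-{[2-hydroxy-4-methoxy-6-(2-oxononyl)benzoyl]oxy}-6-methylbenzoate
Conditions: 1 M aq. HCl, THF, rt
Reagents that add atoms: water, O
Why: Acid-catalysed hydrolysis of the dioxolane; the aryl ester, benzyl ester and methyl ether tolerate dilute aqueous acid at room temperature, and the water present disfavours dehydrative closure of the freed ketone onto the depside carbonyl.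

Step 11
Reactants: 17 benzyl 2-hydroxy-4-{[2-hydroxy-4-methoxy-6-(2-oxononyl)benzoyl]oxy}-6-methylbenzoate
Product: 18 2-hydroxy-4-{[2-hydroxy-4-methoxy-6-(2-oxononyl)benzoyl]oxy}-6-methylbenzoic acid (target, CNP0320117.0)
Conditions: H2 (1 atm), 10 % Pd/C, EtOAc, rt
Reagents that add atoms: none
Why: Hydrogenolysis of the benzyl ester; the non-conjugated ketone, the aryl ester and the phenols are stable to 1 atm H2 over palladium on carbon, and the neutral medium avoids decarboxylation of the orsellinic acid unit.

**Compound list**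

1 | trimethylsulfoxonium iodide | C[S+](C)(C)=O.[I-] | starting material
2 | octanoyl chloride | CCCCCCCC(=O)Cl | starting material
3 | dimethylsulfoxonium methylide | C=S(C)(C)=O | intermediate (not isolated)
4 | 1-[dimethyl(oxo)-lambda6-sulfanylidene]nonan-2-one | CCCCCCCC(=O)C=S(C)(C)=O | intermediate
5 | 2,4-dimethoxybenzoic acid | COc1ccc(C(=O)O)c(OC)c1 | starting material
6 | 2,4-dimethoxy-6-(2-oxononyl)benzoic acid | CCCCCCCC(=O)Cc1cc(OC)cc(OC)c1C(=O)O | intermediate (not isolated)
7 | 3-heptyl-3-hydroxy-6,8-dimethoxy-3,4-dihydro-1H-isochromen-1-one (racemic, transient) | CCCCCCCC1(O)Cc2cc(OC)cc(OC)c2C(=O)O1 | intermediate (not isolated)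
8 | 3-heptyl-6,8-dimethoxy-1H-isochromen-1-one | CCCCCCCC1=Cc2cc(OC)cc(OC)c2C(=O)O1 | intermediate
9 | 3-heptyl-8-hydroxy-6-methoxy-1H-isochromen-1-one | CCCCCCCC1=Cc2cc(OC)cc(O)c2C(=O)O1 | intermediate
10 | 2-hydroxy-4-methoxy-6-(2-oxononyl)benzoic acid | CCCCCCCC(=O)Cc1cc(OC)cc(O)c1C(=O)O | intermediate
11 | benzyl 2-hydroxy-4-methoxy-6-(2-oxononyl)benzoate | CCCCCCCC(=O)Cc1cc(OC)cc(O)c1C(=O)OCc1ccccc1 | intermediate
12 | benzyl 2-[(2-heptyl-1,3-dioxolan-2-yl)methyl]-6-hydroxy-4-methoxybenzoate | CCCCCCCC1(Cc2cc(OC)cc(O)c2C(=O)OCc2ccccc2)OCCO1 | intermediate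
13 | 2-[(2-heptyl-1,3-dioxolan-2-yl)methyl]-6-hydroxy-4-methoxybenzoic acid | CCCCCCCC1(Cc2cc(OC)cc(O)c2C(=O)O)OCCO1 | intermediate
14 | orsellinic acid (2,4-dihydroxy-6-methylbenzoic acid) | Cc1cc(O)cc(O)c1C(=O)O | starting material
15 | benzyl 2,4-dihydroxy-6-methylbenzoate | Cc1cc(O)cc(O)c1C(=O)OCc1ccccc1 | intermediate
16 | benzyl 4-({2-[(2-heptyl-1,3-dioxolan-2-yl)methyl]-6-hydroxy-4-methoxybenzoyl}oxy)-2-hydroxy-6-methylbenzoate | CCCCCCCC1(Cc2cc(OC)cc(O)c2C(=O)Oc2cc(C)c(C(=O)OCc3ccccc3)c(O)c2)OCCO1 | intermediate
17 | benzyl 2-hydroxy-4-{[2-hydroxy-4-methoxy-6-(2-oxononyl)benzoyl]oxy}-6-methylbenzoate | CCCCCCCC(=O)Cc1cc(OC)cc(O)c1C(=O)Oc1cc(C)c(C(=O)OCc2ccccc2)c(O)c1 | intermediate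
18 | 2-hydroxy-4-{[2-hydroxy-4-methoxy-6-(2-oxononyl)benzoyl]oxy}-6-methylbenzoic acid | CCCCCCCC(=O)Cc1cc(OC)cc(O)c1C(=O)Oc1cc(C)c(C(=O)O)c(O)c1 | target

**Step count**

Total steps: 11. Longest linear sequence: 10 (steps 1 to 7 and 9 to 11; step 8 is the side branch).

**Steps most likely to fail**

Step 2 (key step). Metalation may be slow because the C2 methoxy group twists the carboxylate out of the ring plane and can itself bind rhodium. The ylide may also be consumed by protonation or carbene dimerisation before insertion, and dehydration of 6 and 7 may stop short of the lactone. The fallback sets out from octanoyl chloride 2 and comes back at 8. 3,5-Dimethoxyhomophthalic acid F1, assumed to be purchasable, is heated neat with excess 2 at about 200 °C. This should acylate its benzylic methylene and close the lactone to 3-heptyl-6,8-dimethoxy-1-oxo-1H-isochromene-4-carboxylic acid F2. F2 should lose carbon dioxide at that temperature to give 8. This is the classical homophthalic acid route to 3-alkylisocoumarins and uses no C–H activation.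

Step 9. Attack of the phenol on the di-ortho-substituted acyl donor is slow. The O-acylisourea may therefore rearrange to the N-acylurea, or be intercepted by the free C2 hydroxyl of a second acid molecule to give oligomeric esters. The fallback sets out from 12 and comes back at 17. The phenol of 12 is capped with MOMCl and iPr2NEt in CH2Cl2 to give benzyl 2-[(2-heptyl-1,3-dioxolan-2-yl)methyl]-4-methoxy-6-(methoxymethoxy)benzoate F3. Hydrogenolysis (H2, Pd/C, EtOAc) gives 2-[(2-heptyl-1,3-dioxolan-2-yl)methyl]-4-methoxy-6-(methoxymethoxy)benzoic acid F4, which has no free hydroxyl. Coupling with 15 under DCC and DMAP gives benzyl 4-({2-[(2-heptyl-1,3-dioxolan-2-yl)methyl]-4-methoxy-6-(methoxymethoxy)benzoyl}oxy)-2-hydroxy-6-methylbenzoate F5. Aqueous HCl in THF then removes the methoxymethyl ether and the dioxolane together to give 17.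

Step 7. The freed carboxyl group sits next to the dioxolane. It may protonate and open the ketal and then close onto the resulting oxocarbenium ion, so the ketone protection is lost and the material drifts back to the lactone before or during the coupling. The fallback sets out from 10 and comes back at 17, using an acid-stable thioketal.

- 10 is alkylated with allyl bromide and KHCO3 in DMF to give allyl 2-hydroxy-4-methoxy-6-(2-oxononyl)benzoate F6.
- Ethane-1,2-dithiol and BF3·OEt2 in CH2Cl2 at 0 °C give allyl 2-[(2-heptyl-1,3-dithiolan-2-yl)methyl]-6-hydroxy-4-methoxybenzoate F7.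
- The allyl ester is removed with Pd(PPh3)4 (zerovalent palladium) and morpholine in THF to give 2-[(2-heptyl-1,3-dithiolan-2-yl)methyl]-6-hydroxy-4-methoxybenzoic acid F8, which cannot be opened by its own carboxyl group.
- DCC and DMAP coupling with 15 gives benzyl 4-({2-[(2-heptyl-1,3-dithiolan-2-yl)methyl]-6-hydroxy-4-methoxybenzoyl}oxy)-2-hydroxy-6-methylbenzoate F9.
- MeI and CaCO3 in aqueous MeCN at 45 °C remove the dithiolane to give 17, so that no sulfur is left when step 11 is run.

**Further compounds**

F1 | step 2 | 3,5-dimethoxyhomophthalic acid [2-(carboxymethyl)-4,6-dimethoxybenzoic acid] | COc1cc(CC(=O)O)c(C(=O)O)c(OC)c1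
F2 | step 2 | 3-heptyl-6,8-dimethoxy-1-oxo-1H-isochromene-4-carboxylic acid | CCCCCCCC1=C(C(=O)O)c2cc(OC)cc(OC)c2C(=O)O1
F3 | step 9 | benzyl 2-[(2-heptyl-1,3-dioxolan-2-yl)methyl]-4-methoxy-6-(methoxymethoxy)benzoate | CCCCCCCC1(Cc2cc(OC)cc(OCOC)c2C(=O)OCc2ccccc2)OCCO1
F4 | step 9 | 2-[(2-heptyl-1,3-dioxolan-2-yl)methyl]-4-methoxy-6-(methoxymethoxy)benzoic acid | CCCCCCCC1(Cc2cc(OC)cc(OCOC)c2C(=O)O)OCCO1
F5 | step 9 | benzyl 4-({2-[(2-heptyl-1,3-dioxolan-2-yl)methyl]-4-methoxy-6-(methoxymethoxy)benzoyl}oxy)-2-hydroxy-6-methylbenzoate | CCCCCCCC1(Cc2cc(OC)cc(OCOC)c2C(=O)Oc2cc(C)c(C(=O)OCc3ccccc3)c(O)c2)OCCO1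
F6 | step 7 | allyl 2-hydroxy-4-methoxy-6-(2-oxononyl)benzoate | CCCCCCCC(=O)Cc1cc(OC)cc(O)c1C(=O)OCC=C
F7 | step 7 | allyl 2-[(2-heptyl-1,3-dithiolan-2-yl)methyl]-6-hydroxy-4-methoxybenzoate | CCCCCCCC1(Cc2cc(OC)cc(O)c2C(=O)OCC=C)SCCS1
F8 | step 7 | 2-[(2-heptyl-1,3-dithiolan-2-yl)methyl]-6-hydroxy-4-methoxybenzoic acid | CCCCCCCC1(Cc2cc(OC)cc(O)c2C(=O)O)SCCS1
F9 | step 7 | benzyl 4-({2-[(2-heptyl-1,3-dithiolan-2-yl)methyl]-6-hydroxy-4-methoxybenzoyl}oxy)-2-hydroxy-6-methylbenzoate | CCCCCCCC1(Cc2cc(OC)cc(O)c2C(=O)Oc2cc(C)c(C(=O)OCc3ccccc3)c(O)c2)SCCS1
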